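**Plan**

1. Retrosynthesis: the side chain is cut at the CH2–C2 bond of the bicycle (B-alkyl Suzuki–Miyaura coupling of enol triflate 14 with vinyl dioxane 27). Ring B is then cut at C3–C4 and at C1–C8a (bicycle numbering: C1 = CMe2, C2 carries the chain, C3 = CMe, C4 = CH2, C4a/C8a = fusion CH, C5=C6(Me) in ring A).
2. Forward: ring A is bought as 3-methylcyclohex-2-enone. Its two γ-carbons (the methyl carbon, later C4, and the ring CH2, later C8a) flank the enone β-carbon (later C4a). C2 of ring B lies between C1 and C3 and can carry a nitro group, so a 2-nitroallyl acetate acts as a 1,3-dielectrophile and closes ring B in one operation.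
3. The nitro group becomes the C2 ketone (Nef) and then the enol triflate. The ring-A enone is reduced 1,4, trapped and methylated, which fixes C5=C6 and the C6 methyl without a regiochemical choice.
4. Dioxane half: Claisen rearrangement, Brown syn-crotylboration, Shi epoxidation, then perhydrolysis of the epoxide and ring closure on a mesylate, and conversion of the two arms into ester and vinyl.
5. Stereochemistry: C8a from the cinchona amine of the key step (relayed through a transient methyl-bearing centre); C4a from substrate-controlled hydride delivery (cis fusion); the propanoate α-carbon and dioxane C3 from the crotylborane (C3 then inverted by SN2); dioxane C6 from the Shi epoxide (inverted by perhydrolysis).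
6. The two halves are joined in step 17 and the ester is saponified in step 18.

Key step: step 4

Remark: 3, 4, 5 and 6 are carried as stereoisomer mixtures (diastereomers or E/Z) because these elements vanish in step 4; 15 is used racemic.
Assumption: the quinine-derived amine of step 4 is taken to give the (7S) centre of 9; if the opposite sense is found, its quinidine-derived pseudo-enantiomer is used instead.
Assumption: (+)-Ipc2BOMe, from (−)-α-pinene, is taken to be the antipode of the borane that gives (3S,4S)-19; otherwise the reagent from (+)-α-pinene is used.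

**Route**

Step 1
Reactants: 1 2-methyl-1-nitropropan-2-ol; 2 acetaldehyde
Product: 3 2-methyl-3-nitropentane-2,4-diol (mixture of diastereomers)
Conditions: Et3N (0.1 equiv), THF, 0 °C to rt
Reagents that add atoms: none
Why: Henry (nitroaldol) addition of the nitronate of 1 to the aldehyde under a catalytic amine base, mild enough to keep retro-Henry loss of acetone slow; the two new stereocentres are left uncontrolled because both are erased in steps 2 and 4.

Step 2
Reactants: 3 2-methyl-3-nitropentane-2,4-diol
Product: 5 2-methyl-3-nitropent-3-en-2-ol (E/Z mixture), via secondary acetate 4 (not isolated)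
Conditions: Ac2O (1.1 equiv), pyridine, CH2Cl2, 0 °C; then Et3N, 0 °C to rt
Reagents that add atoms: none
Why: selective O-acetylation of the secondary hydroxyl (the tertiary one does not react) and E1cB loss of acetate from the nitronate, the dehydration stage of a Henry condensation, put the nitroalkene on the ethylidene side only; no stereocentre remains.

Step 3
Reactants: 5 2-methyl-3-nitropent-3-en-2-ol
Product: 6 2-methyl-3-nitropent-3-en-2-yl acetate (E/Z mixture)
Conditions: Ac2O, Sc(OTf)3 (1 mol %), MeCN, −20 °C
Reagents that add atoms: acetic anhydride, CC(=O)OC(C)=O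
Why: Lewis acid-catalysed acylation of the hindered tertiary alcohol under non-basic conditions gives the 2-nitroallyl ester, a 1,3-dielectrophile (Michael acceptor with a β′-leaving group); no stereocentre is formed.

Step 4
Reactants: 7 3-methylcyclohex-2-en-1-one (2 equiv); 6 2-methyl-3-nitropent-3-en-2-yl acetate
Product: 9 (4aS,6R,7S)-5,5,7-trimethyl-6-nitro-4,4a,5,6,7,8-hexahydronaphthalen-2(3H)-one, via nitroalkene enone 8 (not isolated)
Conditions: 9-amino-9-deoxy-epi-quinine (20 mol %), 2-fluorobenzoic acid (30 mol %), toluene, 40 °C, slow addition of 6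
Reagents that add atoms: none
Why: Proposed new method: condensation of the primary amine with 7 gives the exocyclic dienamine, whose methyl-derived γ-carbon adds to the ethylidene carbon of 6 (vinylogous Michael addition); the nitronate expels acetate (E1cB) to give the tetrasubstituted nitroalkene 8, and the same catalyst, now as the endocyclic dienamine, delivers the ring γ-carbon to the CMe2 carbon of that nitroalkene, so that both ring-B bonds (CH2–CHMe and CMe2–CH) form in one operation. The closest known reaction types are the amine-catalysed vinylogous Michael addition of 3-methylcyclohex-2-enone to nitroalkenes through dienamines and the [3+3] carbocyclisation of enamines with 2-nitroallyl esters by Michael addition, elimination and second Michael addition. The first bond forms intermolecularly and ring B is then closed by a 6-endo-trig vinylogous Michael addition that creates the quaternary carbon. The methyl-bearing centre C7 is set by the cinchona amine in the intermolecular step; C4a is set in the ring closure by a chair-like transition state with the C7 methyl pseudo-equatorial (allylic 1,3-strain against the nitroalkene), reinforced by the catalyst-bound dienamine; C6 settles with nitro equatorial by nitronate equilibration, and since C6 and C7 are erased later only C4a matters. The step needs reaction at the methyl γ-carbon first and the ring γ-carbon second, not at the α-carbon and not twice on one enone: the first is the known site preference of this dienamine, ring closure through the α-carbon would give a deconjugated and reversibly formed adduct whereas γ-closure restores the enone, and 7 is used in excess.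

Step 5
Reactants: 9 (4aS,6R,7S)-5,5,7-trimethyl-6-nitro-4,4a,5,6,7,8-hexahydronaphthalen-2(3H)-one
Product: 10 (4aS,7S)-5,5,7-trimethyl-4,4a,7,8-tetrahydronaphthalene-2,6(3H,5H)-dione
Conditions: KOH (1.0 equiv), MeOH, 0 °C; then KHSO5 (as 2KHSO5·KHSO4·K2SO4), aq. K2HPO4 buffer, 0 °C to rt
Reagents that add atoms: potassium peroxymonosulfate, [K+].[O-]S(=O)(=O)OO
Why: oxidative Nef reaction in which the potassium nitronate is cleaved at C=N by peroxymonosulfate while the electron-poor enone alkene is left alone; the C7 methyl centre may epimerise but is erased in step 8.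

Step 6
Reactants: 10 (4aS,7S)-5,5,7-trimethyl-4,4a,7,8-tetrahydronaphthalene-2,6(3H,5H)-dione
Product: 12 (4aS,7S,8aS)-5,5,7-trimethyl-6-oxo-3,4,4a,5,6,7,8,8a-octahydronaphthalen-2-yl nonafluorobutane-1-sulfonate, via silyl enol ether 11 (not isolated)
Conditions: [(Ph3P)CuH]6 (3 mol %), PhMe2SiH, toluene, 0 °C to rt; then C4F9SO2F, Bu4NF (5 mol %), THF, 0 °C to rt
Reagents that add atoms: nonafluorobutane-1-sulfonyl fluoride, O=S(=O)(F)C(F)(F)C(F)(F)C(F)(F)C(F)(F)F
Why: copper hydride-catalysed 1,4-hydrosilylation of the β,β-disubstituted enone (the hindered saturated ketone reacts far more slowly) gives the regio-defined silyl enol ether, which fluoride-catalysed sulfonylation converts into the alkenyl nonaflate without enolate equilibration; hydride adds to C8a on the face of the C4a hydrogen, anti to the pseudo-axial C5 methyl, which gives the cis ring fusion.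

Step 7
Reactants: 12 (4aS,7S,8aS)-5,5,7-trimethyl-6-oxo-3,4,4a,5,6,7,8,8a-octahydronaphthalen-2-yl nonafluorobutane-1-sulfonate
Product: 13 (3S,4aR,8aS)-1,1,3,6-tetramethyl-3,4,4a,7,8,8a-hexahydronaphthalen-2(1H)-one
Conditions: Me2CuLi (from CuI and 2 MeLi), THF, −78 to −15 °C
Reagents that add atoms: lithium dimethylcuprate, [Li+].C[Cu-]C
Why: cross-coupling of the alkenyl sulfonate with the cuprate puts the ring-A methyl on the already placed C=C, and the hindered ketone does not add the cuprate; no stereocentre changes.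

Step 8
Reactants: 13 (3S,4aR,8aS)-1,1,3,6-tetramethyl-3,4,4a,7,8,8a-hexahydronaphthalen-2(1H)-one
Product: 14 (4aR,8aS)-1,1,3,6-tetramethyl-1,4,4a,7,8,8a-hexahydronaphthalen-2-yl trifluoromethanesulfonate
Conditions: KN(SiMe3)2, THF, −78 to 0 °C; then PhNTf2, −78 °C to rt
Reagents that add atoms: N-phenylbis(trifluoromethanesulfonimide), O=S(=O)(N(c1ccccc1)S(=O)(=O)C(F)(F)F)C(F)(F)F
Why: enolisation can only occur towards C3 because C1 is quaternary, so O-triflation of the potassium enolate gives the single tetrasubstituted enol triflate and erases the C3 centre.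

Step 9
Reactants: 15 3-methylbut-3-en-2-ol (racemic); 16 ethyl vinyl ether
Product: 18 (4E)-4-methylhex-4-enal, via allyl vinyl ether 17 (not isolated)
Conditions: Hg(OAc)2 (5 mol %), 16 as solvent, reflux; then 135 °C, sealed tube
Reagents that add atoms: none
Why: vinyl ether exchange followed by Claisen rearrangement through a chair transition state with the carbinol methyl equatorial should give the (E)-trisubstituted alkene; the stereocentre of 15 is consumed.

Step 10
Reactants: 18 (4E)-4-methylhex-4-enal
Product: 19 (3S,4S,7E)-3,7-dimethylnona-1,7-dien-4-ol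
Conditions: cis-2-butene, KOtBu, n-BuLi, THF, −78 to −45 °C; (+)-Ipc2BOMe, −78 °C; BF3·OEt2; then 18, −78 °C; NaOH, H2O2, rt
Reagents that add atoms: (Z)-crotylbis(isopinocampheyl)borane made in the flask, C/C=C\CB([C@H]1C[C@H]2C[C@@H]([C@@H]1C)C2(C)C)[C@H]1C[C@H]2C[C@@H]([C@@H]1C)C2(C)C
Why: Brown (Z)-crotylboration through a closed chair transition state gives the syn homoallylic alcohol, the (Z)-geometry fixing the relative and the isopinocampheyl groups the absolute configuration.

Step 11
Reactants: 19 (3S,4S,7E)-3,7-dimethylnona-1,7-dien-4-ol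
Product: 20 (3S,4S,7E)-3,7-dimethylnona-1,7-dien-4-yl methanesulfonate
Conditions: MsCl, Et3N, CH2Cl2, 0 °C
Reagents that add atoms: methanesulfonyl chloride, CS(Cl)(=O)=O
Why: sulfonylation of the secondary alcohol with retention prepares C4 for SN2 displacement and prevents the hydroxyl from opening the epoxide made next.

Step 12
Reactants: 20 (3S,4S,7E)-3,7-dimethylnona-1,7-dien-4-yl methanesulfonate
Product: 21 (3S,4S)-6-[(2R,3R)-2,3-dimethyloxiran-2-yl]-3-methylhex-1-en-4-yl methanesulfonate
Conditions: 1,2:4,5-di-O-isopropylidene-β-D-erythro-2,3-hexodiulo-2,6-pyranose (Shi ketone, 0.3 equiv), KHSO5 (as 2KHSO5·KHSO4·K2SO4), K2CO3, Bu4NHSO4, MeCN/CH2(OMe)2/aq. Na2B4O7 buffer (pH 10.5), 0 °C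
Reagents that add atoms: potassium peroxymonosulfate, [K+].[O-]S(=O)(=O)OO
Why: Shi epoxidation by the chiral dioxirane through the spiro transition state should give the (R,R)-epoxide of the (E)-trisubstituted alkene under reagent control and leave the less electron-rich vinyl group alone.

Step 13
Reactants: 21 (3S,4S)-6-[(2R,3R)-2,3-dimethyloxiran-2-yl]-3-methylhex-1-en-4-yl methanesulfonate
Product: 23 (1R)-1-[(3S,6R)-6-[(2S)-but-3-en-2-yl]-3-methyl-1,2-dioxan-3-yl]ethan-1-ol, via hydroperoxy alcohol 22 (not isolated)
Conditions: H2O2 (anhydrous, in Et2O, excess), H3PMo12O40 (5 mol %), Et2O, rt; aqueous wash; then Cs2CO3, DMF, 0 °C to rt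
Reagents that add atoms: hydrogen peroxide, OO
Why: acid-catalysed perhydrolysis of the trisubstituted epoxide places OOH on the tertiary carbon with inversion, and the hydroperoxide anion then displaces the secondary mesylate in a 6-exo-tet closure with inversion, so both C–O centres of the 1,2-dioxane come from SN2 events.

Step 14
Reactants: 23 (1R)-1-[(3S,6R)-6-[(2S)-but-3-en-2-yl]-3-methyl-1,2-dioxan-3-yl]ethan-1-ol
Product: 25 (2R)-2-[(3R,6S)-6-[(1R)-1-hydroxyethyl]-6-methyl-1,2-dioxan-3-yl]propanoic acid, via aldehyde 24 (not isolated)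
Conditions: O3, MeCN/H2O, 0 °C; then NaClO2, NaH2PO4, H2O, 0 °C to rt
Reagents that add atoms: ozone, [O-][O+]=O; sodium chlorite, [Na+].[O-]Cl=O
Why: ozonolysis of the only C=C in wet acetonitrile gives the aldehyde without a reductant, and chlorite (Lindgren–Pinnick oxidation) takes it to the acid under weakly acidic conditions that should not epimerise the α-centre.

Step 15
Reactants: 25 (2R)-2-[(3R,6S)-6-[(1R)-1-hydroxyethyl]-6-methyl-1,2-dioxan-3-yl]propanoic acid
Product: 26 methyl (2R)-2-[(3R,6S)-6-[(1R)-1-hydroxyethyl]-6-methyl-1,2-dioxan-3-yl]propanoate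
Conditions: Me3SiCHN2, MeOH/toluene, 0 °C
Reagents that add atoms: (trimethylsilyl)diazomethane, C[Si](C)(C)C=[N+]=[N-]
Why: diazoalkane esterification under neutral conditions masks the acid for the dehydration and borane steps without touching the peroxide or the α-centre.

Step 16
Reactants: 26 methyl (2R)-2-[(3R,6S)-6-[(1R)-1-hydroxyethyl]-6-methyl-1,2-dioxan-3-yl]propanoate
Product: 27 methyl (2R)-2-[(3R,6S)-6-ethenyl-6-methyl-1,2-dioxan-3-yl]propanoate
Conditions: methyl N-(triethylammoniosulfonyl)carbamate (Burgess reagent), toluene, 60 °C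
Reagents that add atoms: none
Why: Burgess dehydration by syn-elimination of the sulfamate ester; only the methyl group carries a β-hydrogen (the other neighbour is the quaternary peroxide carbon), so only the vinyl group can form.

Step 17
Reactants: 27 methyl (2R)-2-[(3R,6S)-6-ethenyl-6-methyl-1,2-dioxan-3-yl]propanoate; 14 (4aR,8aS)-1,1,3,6-tetramethyl-1,4,4a,7,8,8a-hexahydronaphthalen-2-yl trifluoromethanesulfonate
Product: 29 methyl (2R)-2-[(3R,6R)-6-methyl-6-{2-[(4aR,8aS)-1,1,3,6-tetramethyl-1,4,4a,7,8,8a-hexahydronaphthalen-2-yl]ethyl}-1,2-dioxan-3-yl]propanoate, via alkylborane 28 (not isolated)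
Conditions: 27, 9-BBN-H dimer, THF, 0 °C to rt; then 14, Pd(dppf)Cl2 (10 mol %), AsPh3 (10 mol %), aq. K3PO4, THF/DMF, rt to 45 °C
Reagents that add atoms: none
Why: anti-Markovnikov hydroboration of the vinyl group and B-alkyl Suzuki–Miyaura coupling with the enol triflate join the halves at the sp2–sp3 bond, the dialkyl peroxide and the ester being expected to tolerate 9-BBN and the palladium catalyst near room temperature; no stereocentre is touched.

Step 18
Reactants: 29 methyl (2R)-2-[(3R,6R)-6-methyl-6-{2-[(4aR,8aS)-1,1,3,6-tetramethyl-1,4,4a,7,8,8a-hexahydronaphthalen-2-yl]ethyl}-1,2-dioxan-3-yl]propanoate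
Product: 30 (2R)-2-[(3R,6R)-6-methyl-6-{2-[(4aR,8aS)-1,1,3,6-tetramethyl-1,4,4a,7,8,8a-hexahydronaphthalen-2-yl]ethyl}-1,2-dioxan-3-yl]propanoic acid
Conditions: LiOH, THF/MeOH/H2O, 0 °C; then 1 M HCl to pH 3
Reagents that add atoms: lithium hydroxide, [Li+].[OH-]
Why: saponification at low temperature, where acyl–oxygen cleavage should outrun α-deprotonation (which would open the β-peroxy ester by E1cB), frees the acid without change at any stereocentre.

**Compound list**

1 | 2-methyl-1-nitropropan-2-ol | CC(C)(O)C[N+](=O)[O-] | starting material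
2 | acetaldehyde | CC=O | starting material
3 | 2-methyl-3-nitropentane-2,4-diol (mixture of diastereomers) | CC(O)C([N+](=O)[O-])C(C)(C)O | intermediate
4 | 4-hydroxy-4-methyl-3-nitropentan-2-yl acetate (mixture of diastereomers) | CC(OC(C)=O)C([N+](=O)[O-])C(C)(C)O | intermediate
5 | 2-methyl-3-nitropent-3-en-2-ol (E/Z mixture) | CC=C([N+](=O)[O-])C(C)(C)O | intermediate
6 | 2-methyl-3-nitropent-3-en-2-yl acetate (E/Z mixture) | CC=C([N+](=O)[O-])C(C)(C)OC(C)=O | intermediate
7 | 3-methylcyclohex-2-en-1-one | CC1=CC(=O)CCC1 | starting material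
8 | 3-[(2S)-2,4-dimethyl-3-nitropent-3-en-1-yl]cyclohex-2-en-1-one | O=C1C=C(C[C@H](C)C([N+](=O)[O-])=C(C)C)CCC1 | intermediate
9 | (4aS,6R,7S)-5,5,7-trimethyl-6-nitro-4,4a,5,6,7,8-hexahydronaphthalen-2(3H)-one | O=C1C=C2C[C@H](C)[C@@H]([N+](=O)[O-])C(C)(C)[C@H]2CC1 | intermediate
10 | (4aS,7S)-5,5,7-trimethyl-4,4a,7,8-tetrahydronaphthalene-2,6(3H,5H)-dione | O=C1C=C2C[C@H](C)C(=O)C(C)(C)[C@H]2CC1 | intermediate
11 | {[(4aS,7S,8aS)-5,5,7-trimethyl-6-oxo-3,4,4a,5,6,7,8,8a-octahydronaphthalen-2-yl]oxy}dimethyl(phenyl)silane | C[Si](C)(c1ccccc1)OC1=C[C@H]2C[C@H](C)C(=O)C(C)(C)[C@H]2CC1 | intermediate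
12 | (4aS,7S,8aS)-5,5,7-trimethyl-6-oxo-3,4,4a,5,6,7,8,8a-octahydronaphthalen-2-yl nonafluorobutane-1-sulfonate | O=S(=O)(OC1=C[C@H]2C[C@H](C)C(=O)C(C)(C)[C@H]2CC1)C(F)(F)C(F)(F)C(F)(F)C(F)(F)F | intermediate
13 | (3S,4aR,8aS)-1,1,3,6-tetramethyl-3,4,4a,7,8,8a-hexahydronaphthalen-2(1H)-one | CC1=C[C@H]2C[C@H](C)C(=O)C(C)(C)[C@H]2CC1 | intermediate
14 | (4aR,8aS)-1,1,3,6-tetramethyl-1,4,4a,7,8,8a-hexahydronaphthalen-2-yl trifluoromethanesulfonate | CC1=C[C@H]2CC(C)=C(OS(=O)(=O)C(F)(F)F)C(C)(C)[C@H]2CC1 | intermediate
15 | 3-methylbut-3-en-2-ol (racemic) | CC(O)C(C)=C | starting material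
16 | ethyl vinyl ether | C=COCC | starting material
17 | 3-(ethenyloxy)-2-methylbut-1-ene (racemic) | C=COC(C)C(C)=C | intermediate
18 | (4E)-4-methylhex-4-enal | C/C=C(\C)CCC=O | intermediate
19 | (3S,4S,7E)-3,7-dimethylnona-1,7-dien-4-ol | C/C=C(\C)CC[C@H](O)[C@@H](C)C=C | intermediate
20 | (3S,4S,7E)-3,7-dimethylnona-1,7-dien-4-yl methanesulfonate | C/C=C(\C)CC[C@H](OS(C)(=O)=O)[C@@H](C)C=C | intermediate
21 | (3S,4S)-6-[(2R,3R)-2,3-dimethyloxiran-2-yl]-3-methylhex-1-en-4-yl methanesulfonate | C[C@H]1O[C@]1(C)CC[C@H](OS(C)(=O)=O)[C@@H](C)C=C | intermediate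
22 | (3S,4S,7S,8R)-7-hydroperoxy-8-hydroxy-3,7-dimethylnon-1-en-4-yl methanesulfonate | C[C@@H](O)[C@@](C)(OO)CC[C@H](OS(C)(=O)=O)[C@@H](C)C=C | intermediate
23 | (1R)-1-[(3S,6R)-6-[(2S)-but-3-en-2-yl]-3-methyl-1,2-dioxan-3-yl]ethan-1-ol | C[C@@H](O)[C@]1(C)CC[C@H]([C@@H](C)C=C)OO1 | intermediate
24 | (2R)-2-[(3R,6S)-6-[(1R)-1-hydroxyethyl]-6-methyl-1,2-dioxan-3-yl]propanal | C[C@@H](O)[C@]1(C)CC[C@H]([C@@H](C)C=O)OO1 | intermediate
25 | (2R)-2-[(3R,6S)-6-[(1R)-1-hydroxyethyl]-6-methyl-1,2-dioxan-3-yl]propanoic acid | C[C@@H](O)[C@]1(C)CC[C@H]([C@@H](C)C(=O)O)OO1 | intermediate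
26 | methyl (2R)-2-[(3R,6S)-6-[(1R)-1-hydroxyethyl]-6-methyl-1,2-dioxan-3-yl]propanoate | C[C@@H](O)[C@]1(C)CC[C@H]([C@@H](C)C(=O)OC)OO1 | intermediate
27 | methyl (2R)-2-[(3R,6S)-6-ethenyl-6-methyl-1,2-dioxan-3-yl]propanoate | C=C[C@]1(C)CC[C@H]([C@@H](C)C(=O)OC)OO1 | intermediate
28 | methyl (2R)-2-[(3R,6R)-6-[2-(9-borabicyclo[3.3.1]nonan-9-yl)ethyl]-6-methyl-1,2-dioxan-3-yl]propanoate | C(C[C@]1(C)CC[C@H]([C@@H](C)C(=O)OC)OO1)B1C2CCCC1CCC2 | intermediate
29 | methyl (2R)-2-[(3R,6R)-6-methyl-6-{2-[(4aR,8aS)-1,1,3,6-tetramethyl-1,4,4a,7,8,8a-hexahydronaphthalen-2-yl]ethyl}-1,2-dioxan-3-yl]propanoate | CC1=C[C@H]2CC(C)=C(CC[C@]3(C)CC[C@H]([C@@H](C)C(=O)OC)OO3)C(C)(C)[C@H]2CC1 | intermediate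
30 | (2R)-2-[(3R,6R)-6-methyl-6-{2-[(4aR,8aS)-1,1,3,6-tetramethyl-1,4,4a,7,8,8a-hexahydronaphthalen-2-yl]ethyl}-1,2-dioxan-3-yl]propanoic acid | CC1=C[C@H]2CC(C)=C(CC[C@]3(C)CC[C@H]([C@@H](C)C(=O)O)OO3)C(C)(C)[C@H]2CC1 | target

**Totals and risks**

Total steps: 18. Longest linear sequence: 10 steps (steps 1–8, 17, 18; the dioxane branch, steps 9–16, 17, 18, has the same length).

Steps most likely to fail:

1. Step 4 (proposed new method). The amine catalyst may be alkylated by 6 and drop out of the cycle; the ring may close through the enone α-carbon instead of the γ-carbon; or facial control in the ring closure may be low. The fallback sets out from 7 and 6 and comes back at 9, running the two Michael additions as separate, individually known operations. The dienamine-catalysed vinylogous Michael addition with loss of acetate is stopped at the open nitroalkene 8 (lower temperature, isolation). Compound 8 is converted with Me3SiCl, NaI and Et3N in MeCN into its linear endocyclic silyl dienol ether, {[3-((2S)-2,4-dimethyl-3-nitropent-3-en-1-yl)cyclohexa-1,3-dien-1-yl]oxy}trimethylsilane F1. The ring is then closed by an intramolecular vinylogous Mukaiyama–Michael addition to the nitroalkene (TiCl4, CH2Cl2, −78 °C), which is γ-selective by the nature of silyl dienol ethers; hydrolysis of the silyl nitronate gives 9.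

2. Step 17. Oxidative addition and transmetalation at the tetrasubstituted triflate next to CMe2 may be too slow. Protodeboronation, β-hydride elimination, base-induced opening of the β-peroxy ester, or reduction of the O–O bond by the borane or by zerovalent palladium could then take over. The fallback sets out from 14 and 27 and comes back at 29. Mizoroki–Heck coupling of 14 with the vinyl group of 27 (Pd(OAc)2, P(o-tol)3, K2CO3, DMF, 70 °C) can only give the (E)-diene, because the quaternary side has no β-hydrogen. The product is methyl (2R)-2-[(3R,6S)-6-methyl-6-{(E)-2-[(4aR,8aS)-1,1,3,6-tetramethyl-1,4,4a,7,8,8a-hexahydronaphthalen-2-yl]ethenyl}-1,2-dioxan-3-yl]propanoate F2. Diimide (2-nitrobenzenesulfonohydrazide, Et3N, rt) should then reduce only the disubstituted C=C, leaving the tetrasubstituted and trisubstituted alkenes and the peroxide, to give 29.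

3. Step 13. Partial ionisation at the tertiary epoxide carbon would erode the inversion; H2O2 could attack the secondary epoxide carbon; and under base the β-hydroxy hydroperoxide may fragment or the mesylate may eliminate. The fallback sets out from 21 and comes back at 23, with the order of the two C–O bond formations reversed. The mesylate of 21 is displaced first by H2O2/KOH in MeOH–H2O (SN2 with inversion; the epoxide is stable to base) to give (2R,3R)-2-[(3R,4S)-3-hydroperoxy-4-methylhex-5-en-1-yl]-2,3-dimethyloxirane F3. The ring is then closed with camphorsulfonic acid in CH2Cl2 by 6-exo opening of the epoxide at its tertiary carbon by the tethered hydroperoxide. This intramolecular anti opening is stereospecific and gives 23.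

Further compounds
F1 | step 4 | {[3-((2S)-2,4-dimethyl-3-nitropent-3-en-1-yl)cyclohexa-1,3-dien-1-yl]oxy}trimethylsilane | C[Si](C)(C)OC1=CC(C[C@H](C)C([N+](=O)[O-])=C(C)C)=CCC1
F2 | step 17 | methyl (2R)-2-[(3R,6S)-6-methyl-6-{(E)-2-[(4aR,8aS)-1,1,3,6-tetramethyl-1,4,4a,7,8,8a-hexahydronaphthalen-2-yl]ethenyl}-1,2-dioxan-3-yl]propanoate | CC1=C[C@H]2CC(C)=C(/C=C/[C@]3(C)CC[C@H]([C@@H](C)C(=O)OC)OO3)C(C)(C)[C@H]2CC1
F3 | step 13 | (2R,3R)-2-[(3R,4S)-3-hydroperoxy-4-methylhex-5-en-1-yl]-2,3-dimethyloxirane | C[C@H]1O[C@]1(C)CC[C@@H](OO)[C@@H](C)C=C
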